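## Retrosynthetic overview

1. IN0404 is the (7S,8R)-erythro 8-O-4' neolignan. The last operations only unmask hydroxyl groups (two silyl ethers by fluoride, one aryl benzyl ether by hydrogenolysis). No ring is formed: ring A (guaiacyl) and ring B (syringyl) are both bought.
2. The erythro C7 carbinol comes from the threo C7 carbinol by Mitsunobu inversion, with C8 untouched and C9-OH masked as a TBS ether.
3. The C7–C8 bond comes from an Evans boron syn-aldol of an N-(aryloxyacetyl)-(S)-4-benzyloxazolidinone with 4-benzyloxy-3-methoxybenzaldehyde. Reductive removal of the auxiliary then gives C9H2OH.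
4. The aryloxyacetic acid comes from 4-allyl-2,6-dimethoxyphenol. Williamson etherification with ethyl bromoacetate makes the C8–O–C4' bond, hydroboration–oxidation of the allyl group makes the propanol chain, and TBDPS protects it.

Assumption: C7 is the benzylic carbinol carbon, C8 the aryloxy-bearing carbon and C9 the CH2OH carbon. CIP analysis of the given SMILES gives (7S,8R), which is the erythro (anti in zig-zag) isomer, so a syn-aldol adduct is threo and C7 must be inverted once.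

## Route

Step 1
Reactants: 1 4-allyl-2,6-dimethoxyphenol; 2 ethyl bromoacetate
Product: 3 ethyl 2-(4-allyl-2,6-dimethoxyphenoxy)acetate
Conditions: K2CO3 (2 equiv), acetone, reflux, 12 h
Reagents that add atoms: none
Why: Williamson ether synthesis (SN2), in which the phenoxide of 1 displaces bromide from the unhindered, activated α-bromo ester while K2CO3 leaves the allyl group and the ester alone.

Step 2
Reactants: 3 ethyl 2-(4-allyl-2,6-dimethoxyphenoxy)acetate
Product: 5 ethyl 2-[4-(3-hydroxypropyl)-2,6-dimethoxyphenoxy]acetate, via B-alkyl-9-BBN adduct 4 (not isolated)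
Conditions: 9-BBN (1.3 equiv, 0.5 M in THF), 0 °C to rt; then NaBO3·4H2O (5 equiv), THF/H2O, rt
Reagents that add atoms: 9-BBN, B1C2CCCC1CCC2 (its boron framework stays in 4 only); NaBO3·4H2O, [Na+].[Na+].O[B-]1(O)OO[B-](O)(O)OO1 (gives the hydroxyl oxygen of 5)
Why: Brown hydroboration–oxidation, in which bulky 9-BBN adds anti-Markovnikov to the terminal alkene far faster than it attacks an ester and mild perborate oxidises the C–B bond without saponifying the ethyl ester.

Step 3
Reactants: 5 ethyl 2-[4-(3-hydroxypropyl)-2,6-dimethoxyphenoxy]acetate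
Product: 6 ethyl 2-{4-[3-(tert-butyldiphenylsilyloxy)propyl]-2,6-dimethoxyphenoxy}acetate
Conditions: TBDPSCl (1.1 equiv), imidazole (2.2 equiv), DMF, 0 °C to rt
Reagents that add atoms: TBDPSCl, CC(C)(C)[Si](Cl)(c1ccccc1)c1ccccc1
Why: Imidazole-promoted silyl ether protection of the only free hydroxyl gives a TBDPS ether that withstands the later hydroxide, boron triflate, hydride and carbonate steps.

Step 4
Reactants: 6 ethyl 2-{4-[3-(tert-butyldiphenylsilyloxy)propyl]-2,6-dimethoxyphenoxy}acetate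
Product: 8 2-{4-[3-(tert-butyldiphenylsilyloxy)propyl]-2,6-dimethoxyphenoxy}acetic acid, via lithium carboxylate 7 (not isolated)
Conditions: LiOH·H2O (2 equiv), THF/H2O 3:1, 0 °C to rt; then 1 M HCl to pH 3, 0 °C
Reagents that add atoms: LiOH, [Li+].[OH-] (one oxygen of the carboxyl group; lithium in 7 only)
Why: Ester saponification (acyl–oxygen cleavage) of an activated aryloxyacetate is fast at room temperature, and the TBDPS ether and the aryl ethers are inert to LiOH and to brief dilute acid.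

Step 5
Reactants: 8 2-{4-[3-(tert-butyldiphenylsilyloxy)propyl]-2,6-dimethoxyphenoxy}acetic acid; 9 (S)-4-benzyloxazolidin-2-one
Product: 11 (S)-4-benzyl-3-(2-{4-[3-(tert-butyldiphenylsilyloxy)propyl]-2,6-dimethoxyphenoxy}acetyl)oxazolidin-2-one, via pivalic mixed anhydride 10 (not isolated)
Conditions: PivCl (1.05 equiv), Et3N (2.5 equiv), THF, −20 °C, 1 h; then LiCl (1.1 equiv), 9 (1.0 equiv), −20 °C to rt
Reagents that add atoms: pivaloyl chloride, CC(C)(C)C(=O)Cl (pivaloyl group in 10 only)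
Why: Mixed-anhydride N-acylation of the Evans auxiliary, in which the LiCl/Et3N-activated oxazolidinone attacks the unhindered aryloxyacetyl carbonyl of 10 rather than the tert-butyl-shielded one, and the auxiliary stereocentre is not involved.

Step 6
Reactants: 11 (S)-4-benzyl-3-(2-{4-[3-(tert-butyldiphenylsilyloxy)propyl]-2,6-dimethoxyphenoxy}acetyl)oxazolidin-2-one; 12 4-benzyloxy-3-methoxybenzaldehyde
Product: 15 (S)-4-benzyl-3-[(2S,3R)-3-(4-benzyloxy-3-methoxyphenyl)-2-{4-[3-(tert-butyldiphenylsilyloxy)propyl]-2,6-dimethoxyphenoxy}-3-hydroxypropanoyl]oxazolidin-2-one (syn = threo), via (Z)-dibutylboron enolate 13 (not isolated), via dibutylboron aldolate 14 (not isolated)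
Conditions: Bu2BOTf (1.2 equiv), Et3N (1.4 equiv), CH2Cl2, −78 to 0 °C; 12 (1.2 equiv), −78 to 0 °C; then pH 7 phosphate buffer, MeOH, 30% H2O2, 0 °C
Reagents that add atoms: Bu2BOTf, CCCCB(CCCC)OS(=O)(=O)C(F)(F)F (Bu2B group in 13 and 14 only)
Why: Evans syn-aldol, in which soft enolisation gives only the (Z)-boron enolate 13, which adds to 12 through a closed Zimmerman–Traxler chair with the auxiliary carbonyl turned away from the enolate oxygen and its benzyl group shielding one face, so C8 is set as the target needs (2S here, 8R once C9 is CH2OH) and C7 is set as 3R.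

Step 7
Reactants: 15 the syn-aldol adduct
Product: 16 (1R,2R)-1-(4-benzyloxy-3-methoxyphenyl)-2-{4-[3-(tert-butyldiphenylsilyloxy)propyl]-2,6-dimethoxyphenoxy}propane-1,3-diol (threo)
Conditions: LiBH4 (2 equiv), H2O (2 equiv), THF/Et2O, 0 °C
Reagents that add atoms: none
Why: Reductive cleavage of the N-acyloxazolidinone, in which hydride attacks the activated exocyclic imide carbonyl and the released aldehyde is reduced at once, gives the C9 alcohol at 0 °C without touching C7 or C8 and returns the auxiliary.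

Step 8
Reactants: 16 the threo 1,3-diol
Product: 17 (1R,2R)-1-(4-benzyloxy-3-methoxyphenyl)-3-(tert-butyldimethylsilyloxy)-2-{4-[3-(tert-butyldiphenylsilyloxy)propyl]-2,6-dimethoxyphenoxy}propan-1-ol
Conditions: TBSCl (1.05 equiv), imidazole (2 equiv), CH2Cl2, 0 °C
Reagents that add atoms: TBSCl, CC(C)(C)[Si](C)(C)Cl
Why: Chemoselective silyl ether protection, in which the primary C9 hydroxyl reacts much faster than the hindered secondary benzylic C7 hydroxyl and leaves the latter free for inversion.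

Step 9
Reactants: 17 the threo C9-TBS alcohol
Product: 19 (1S,2R)-1-(4-benzyloxy-3-methoxyphenyl)-3-(tert-butyldimethylsilyloxy)-2-{4-[3-(tert-butyldiphenylsilyloxy)propyl]-2,6-dimethoxyphenoxy}propyl 4-nitrobenzoate (erythro), via alkoxyphosphonium 4-nitrobenzoate 18 (not isolated)
Conditions: 4-O2NC6H4CO2H (3 equiv), PPh3 (3 equiv), DIAD (3 equiv), THF, 0 °C to rt
Reagents that add atoms: 4-nitrobenzoic acid, O=C(O)c1ccc(cc1)[N+](=O)[O-]; PPh3, c1ccc(cc1)P(c1ccccc1)c1ccccc1 (in 18 only)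
Why: Mitsunobu reaction, in which the C7 hydroxyl becomes the oxyphosphonium leaving group of 18 and is displaced from the rear by the acidic 4-nitrobenzoate (SN2), inverting C7 from R to S (threo to erythro) while C8 is not touched.

Step 10
Reactants: 19 the erythro 4-nitrobenzoate
Product: 20 (1S,2R)-1-(4-benzyloxy-3-methoxyphenyl)-3-(tert-butyldimethylsilyloxy)-2-{4-[3-(tert-butyldiphenylsilyloxy)propyl]-2,6-dimethoxyphenoxy}propan-1-ol (erythro)
Conditions: K2CO3 (0.2 equiv), MeOH/THF 2:1, 0 °C to rt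
Reagents that add atoms: none
Why: Base-catalysed transesterification (methanolysis) of the electron-poor benzoate cleaves the acyl–oxygen bond, so the C7–O bond and its new configuration are kept, and the benzyl-capped phenol rules out quinone methide formation.

Step 11
Reactants: 20 the erythro bis-silyl ether
Product: 21 (1S,2R)-1-(4-benzyloxy-3-methoxyphenyl)-2-[4-(3-hydroxypropyl)-2,6-dimethoxyphenoxy]propane-1,3-diol
Conditions: Bu4NF (4 equiv), AcOH (4 equiv), THF, rt, 16 h
Reagents that add atoms: none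
Why: Fluoride-mediated desilylation driven by the strong Si–F bond removes the TBS and TBDPS ethers together, and the acetic acid buffer keeps the medium near neutral so no C–O bond at C7 or C8 is disturbed.

Step 12
Reactants: 21 the O-benzyl triol
Product: 22 IN0404, (1S,2R)-1-(4-hydroxy-3-methoxyphenyl)-2-[4-(3-hydroxypropyl)-2,6-dimethoxyphenoxy]propane-1,3-diol
Conditions: H2 (1 atm), 10% Pd/C, EtOAc/EtOH 1:1, rt, stopped after uptake of one equivalent
Reagents that add atoms: none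
Why: Catalytic hydrogenolysis of an aryl benzyl ether is much faster under neutral conditions than loss of the secondary benzylic hydroxyl or of the alkyl aryl ether, so the phenol is freed with both stereocentres intact.

## Compound list

1 | 4-allyl-2,6-dimethoxyphenol | C=CCc1cc(OC)c(O)c(OC)c1 | starting material
2 | ethyl bromoacetate | CCOC(=O)CBr | starting material
3 | ethyl 2-(4-allyl-2,6-dimethoxyphenoxy)acetate | C=CCc1cc(OC)c(OCC(=O)OCC)c(OC)c1 | intermediate
4 | B-alkyl-9-BBN adduct of 3 (formed in the flask) | CCOC(=O)COc1c(OC)cc(CCCB2C3CCCC2CCC3)cc1OC | intermediate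
5 | ethyl 2-[4-(3-hydroxypropyl)-2,6-dimethoxyphenoxy]acetate | CCOC(=O)COc1c(OC)cc(CCCO)cc1OC | intermediate
6 | ethyl 2-{4-[3-(tert-butyldiphenylsilyloxy)propyl]-2,6-dimethoxyphenoxy}acetate | CCOC(=O)COc1c(OC)cc(CCCO[Si](c2ccccc2)(c2ccccc2)C(C)(C)C)cc1OC | intermediate
7 | lithium carboxylate of 8 (formed in the flask) | [Li+].[O-]C(=O)COc1c(OC)cc(CCCO[Si](c2ccccc2)(c2ccccc2)C(C)(C)C)cc1OC | intermediate
8 | 2-{4-[3-(tert-butyldiphenylsilyloxy)propyl]-2,6-dimethoxyphenoxy}acetic acid | OC(=O)COc1c(OC)cc(CCCO[Si](c2ccccc2)(c2ccccc2)C(C)(C)C)cc1OC | intermediate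
9 | (S)-4-benzyloxazolidin-2-one | O=C1N[C@@H](Cc2ccccc2)CO1 | starting material
10 | pivalic mixed anhydride of 8 (formed in the flask) | CC(C)(C)C(=O)OC(=O)COc1c(OC)cc(CCCO[Si](c2ccccc2)(c2ccccc2)C(C)(C)C)cc1OC | intermediate
11 | (S)-4-benzyl-3-(2-{4-[3-(tert-butyldiphenylsilyloxy)propyl]-2,6-dimethoxyphenoxy}acetyl)oxazolidin-2-one | O=C(COc1c(OC)cc(CCCO[Si](c2ccccc2)(c2ccccc2)C(C)(C)C)cc1OC)N1[C@@H](Cc2ccccc2)COC1=O | intermediate
12 | 4-benzyloxy-3-methoxybenzaldehyde | COc1cc(C=O)ccc1OCc1ccccc1 | starting material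
13 | (Z)-dibutylboron enolate of 11 (formed in the flask) | CCCCB(CCCC)O/C(=C\Oc1c(OC)cc(CCCO[Si](c2ccccc2)(c2ccccc2)C(C)(C)C)cc1OC)N1[C@@H](Cc2ccccc2)COC1=O | intermediate
14 | dibutylboron aldolate of 15 (formed in the flask) | COc1cc([C@@H](OB(CCCC)CCCC)[C@@H](C(=O)N2[C@@H](Cc3ccccc3)COC2=O)Oc2c(OC)cc(CCCO[Si](c3ccccc3)(c3ccccc3)C(C)(C)C)cc2OC)ccc1OCc1ccccc1 | intermediate
15 | (S)-4-benzyl-3-[(2S,3R)-3-(4-benzyloxy-3-methoxyphenyl)-2-{4-[3-(tert-butyldiphenylsilyloxy)propyl]-2,6-dimethoxyphenoxy}-3-hydroxypropanoyl]oxazolidin-2-one | COc1cc([C@@H](O)[C@@H](C(=O)N2[C@@H](Cc3ccccc3)COC2=O)Oc2c(OC)cc(CCCO[Si](c3ccccc3)(c3ccccc3)C(C)(C)C)cc2OC)ccc1OCc1ccccc1 | intermediate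
16 | (1R,2R)-1-(4-benzyloxy-3-methoxyphenyl)-2-{4-[3-(tert-butyldiphenylsilyloxy)propyl]-2,6-dimethoxyphenoxy}propane-1,3-diol | COc1cc([C@@H](O)[C@@H](CO)Oc2c(OC)cc(CCCO[Si](c3ccccc3)(c3ccccc3)C(C)(C)C)cc2OC)ccc1OCc1ccccc1 | intermediate
17 | (1R,2R)-1-(4-benzyloxy-3-methoxyphenyl)-3-(tert-butyldimethylsilyloxy)-2-{4-[3-(tert-butyldiphenylsilyloxy)propyl]-2,6-dimethoxyphenoxy}propan-1-ol | COc1cc([C@@H](O)[C@@H](CO[Si](C)(C)C(C)(C)C)Oc2c(OC)cc(CCCO[Si](c3ccccc3)(c3ccccc3)C(C)(C)C)cc2OC)ccc1OCc1ccccc1 | intermediate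
18 | alkoxyphosphonium 4-nitrobenzoate of 17 (formed in the flask) | COc1cc([C@@H](O[P+](c2ccccc2)(c2ccccc2)c2ccccc2)[C@@H](CO[Si](C)(C)C(C)(C)C)Oc2c(OC)cc(CCCO[Si](c3ccccc3)(c3ccccc3)C(C)(C)C)cc2OC)ccc1OCc1ccccc1.O=C([O-])c1ccc([N+](=O)[O-])cc1 | intermediate
19 | (1S,2R)-1-(4-benzyloxy-3-methoxyphenyl)-3-(tert-butyldimethylsilyloxy)-2-{4-[3-(tert-butyldiphenylsilyloxy)propyl]-2,6-dimethoxyphenoxy}propyl 4-nitrobenzoate | COc1cc([C@H](OC(=O)c2ccc([N+](=O)[O-])cc2)[C@@H](CO[Si](C)(C)C(C)(C)C)Oc2c(OC)cc(CCCO[Si](c3ccccc3)(c3ccccc3)C(C)(C)C)cc2OC)ccc1OCc1ccccc1 | intermediate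
20 | (1S,2R)-1-(4-benzyloxy-3-methoxyphenyl)-3-(tert-butyldimethylsilyloxy)-2-{4-[3-(tert-butyldiphenylsilyloxy)propyl]-2,6-dimethoxyphenoxy}propan-1-ol | COc1cc([C@H](O)[C@@H](CO[Si](C)(C)C(C)(C)C)Oc2c(OC)cc(CCCO[Si](c3ccccc3)(c3ccccc3)C(C)(C)C)cc2OC)ccc1OCc1ccccc1 | intermediate
21 | (1S,2R)-1-(4-benzyloxy-3-methoxyphenyl)-2-[4-(3-hydroxypropyl)-2,6-dimethoxyphenoxy]propane-1,3-diol | COc1cc([C@H](O)[C@@H](CO)Oc2c(OC)cc(CCCO)cc2OC)ccc1OCc1ccccc1 | intermediate
22 | IN0404, (1S,2R)-1-(4-hydroxy-3-methoxyphenyl)-2-[4-(3-hydroxypropyl)-2,6-dimethoxyphenoxy]propane-1,3-diol | COc1cc([C@H](O)[C@@H](CO)Oc2c(OC)cc(CCCO)cc2OC)ccc1O | target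

## Step count and weak points

Total step count: 12. Longest linear sequence: 12 steps (1 to 22).

**Step 9 (Mitsunobu inversion).**
- Risk: the oxyphosphonium group sits on an electron-rich benzylic carbon next to a bulky aryloxy carbon. Partial ionisation (erosion of the inversion) or elimination to the enol ether can therefore compete.
- Fallback: inversion by oxidation and catalyst-controlled reduction. It sets out from 17, which Dess–Martin periodinane in CH2Cl2 at 0 °C to rt oxidises to (R)-1-(4-benzyloxy-3-methoxyphenyl)-3-(tert-butyldimethylsilyloxy)-2-{4-[3-(tert-butyldiphenylsilyloxy)propyl]-2,6-dimethoxyphenoxy}propan-1-one F1.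
- Noyori asymmetric transfer hydrogenation of this aryl ketone follows, with RuCl[(R,R)-TsDPEN](p-cymene) (2 mol%) in HCO2H/Et3N 5:2 at rt. It delivers hydride in the sense that gives (R)-1-phenylethanol from acetophenone, which here is the 7S carbinol.
- The fallback comes back to the route at 20, bypassing 18 and 19.

**Step 6 (boron aldol).**
- Risk: the di-ortho-methoxy aryloxy group is bulky and Lewis basic. It may slow enolisation by Bu2BOTf or lower the conversion.
- Fallback: a titanium enolate of a thione auxiliary. It sets out from 8, which DCC and catalytic DMAP couple with bought (S)-4-benzyl-1,3-oxazolidine-2-thione to give (S)-4-benzyl-3-(2-{4-[3-(tert-butyldiphenylsilyloxy)propyl]-2,6-dimethoxyphenoxy}acetyl)oxazolidine-2-thione F2.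
- TiCl4 (1.05 equiv), iPr2NEt (1.1 equiv) and N-methylpyrrolidinone (1 equiv) in CH2Cl2 at 0 °C give the chlorotitanium (Z)-enolate F3. This adds 12 through a non-chelated chair to the trichlorotitanium aldolate F4.
- Aqueous quench gives the Evans-syn adduct (S)-4-benzyl-3-[(2S,3R)-3-(4-benzyloxy-3-methoxyphenyl)-2-{4-[3-(tert-butyldiphenylsilyloxy)propyl]-2,6-dimethoxyphenoxy}-3-hydroxypropanoyl]oxazolidine-2-thione F5.
- NaBH4 in THF/H2O at 0 °C cleaves the very reactive thioimide, and the fallback comes back to the route at 16.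

**Step 7 (reductive removal of the auxiliary).**
- Risk: with a hindered α-branched imide, hydride can open the oxazolidinone ring instead. The lithium aldolate of an electron-rich benzaldehyde can also undergo retro-aldol cleavage.
- Fallback: hydrolysis first, reduction second. It sets out from 15, which LiOH/H2O2 in THF/H2O at 0 °C cleaves selectively at the exocyclic carbonyl.
- Na2SO3 quench and acidification with HCl give (2S,3R)-3-(4-benzyloxy-3-methoxyphenyl)-2-{4-[3-(tert-butyldiphenylsilyloxy)propyl]-2,6-dimethoxyphenoxy}-3-hydroxypropanoic acid F6.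
- BH3·THF (0 °C to rt) then reduces the carboxylic acid chemoselectively, and the fallback comes back to the route at 16.

## Further compounds

F1 | step 9 | (R)-1-(4-benzyloxy-3-methoxyphenyl)-3-(tert-butyldimethylsilyloxy)-2-{4-[3-(tert-butyldiphenylsilyloxy)propyl]-2,6-dimethoxyphenoxy}propan-1-one | COc1cc(C(=O)[C@@H](CO[Si](C)(C)C(C)(C)C)Oc2c(OC)cc(CCCO[Si](c3ccccc3)(c3ccccc3)C(C)(C)C)cc2OC)ccc1OCc1ccccc1
F2 | step 6 | (S)-4-benzyl-3-(2-{4-[3-(tert-butyldiphenylsilyloxy)propyl]-2,6-dimethoxyphenoxy}acetyl)oxazolidine-2-thione | O=C(COc1c(OC)cc(CCCO[Si](c2ccccc2)(c2ccccc2)C(C)(C)C)cc1OC)N1[C@@H](Cc2ccccc2)COC1=S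
F3 | step 6 | chlorotitanium (Z)-enolate of F2 | Cl[Ti](Cl)(Cl)O/C(=C\Oc1c(OC)cc(CCCO[Si](c2ccccc2)(c2ccccc2)C(C)(C)C)cc1OC)N1[C@@H](Cc2ccccc2)COC1=S
F4 | step 6 | trichlorotitanium aldolate of F5 | COc1cc([C@@H](O[Ti](Cl)(Cl)Cl)[C@@H](C(=O)N2[C@@H](Cc3ccccc3)COC2=S)Oc2c(OC)cc(CCCO[Si](c3ccccc3)(c3ccccc3)C(C)(C)C)cc2OC)ccc1OCc1ccccc1
F5 | step 6 | (S)-4-benzyl-3-[(2S,3R)-3-(4-benzyloxy-3-methoxyphenyl)-2-{4-[3-(tert-butyldiphenylsilyloxy)propyl]-2,6-dimethoxyphenoxy}-3-hydroxypropanoyl]oxazolidine-2-thione | COc1cc([C@@H](O)[C@@H](C(=O)N2[C@@H](Cc3ccccc3)COC2=S)Oc2c(OC)cc(CCCO[Si](c3ccccc3)(c3ccccc3)C(C)(C)C)cc2OC)ccc1OCc1ccccc1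
F6 | step 7 | (2S,3R)-3-(4-benzyloxy-3-methoxyphenyl)-2-{4-[3-(tert-butyldiphenylsilyloxy)propyl]-2,6-dimethoxyphenoxy}-3-hydroxypropanoic acid | COc1cc([C@@H](O)[C@@H](C(=O)O)Oc2c(OC)cc(CCCO[Si](c3ccccc3)(c3ccccc3)C(C)(C)C)cc2OC)ccc1OCc1ccccc1
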